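The rate constants are invented; no experiment stands behind them.

A closed, stirred vessel holds substrate that free catalyst opens, and the open intermediate then has several ways out, one of them leading to target.

    substrate + free catalyst → free catalyst + open intermediate (k1 = 441 M⁻¹ min⁻¹)
    free catalyst + open intermediate ⇌ catalyst intermediate (K2 = 10.3 M⁻¹, k2 = 856 M⁻¹ min⁻¹)
    partner + catalyst intermediate → free catalyst + target (k3 = 345 M⁻¹ min⁻¹)
    substrate + open intermediate → side product (k4 = 1.08 M⁻¹ min⁻¹)
    open intermediate → decomposed reagent (k5 = 0.0828 min⁻¹)

substrate 34 mM; partner 68.0 mM; free catalyst 41 µM; time 30 h

* why nothing more happens at 30 h, or that something still does (no working catalyst is left / it is still moving / forward and back rates have come level / all of the substrate has reacted / the partner has run out first)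
* share of the substrate used up at 30 h
* target at 30 h, in percent of the substrate charged
* side product at 30 h, in percent of the substrate charged
* amount of target if the flask were left three thousand times as long, in percent of the substrate charged

- percent here means substrate units held: one side product counts as two
- the reaction counts as stopped when no species that holds the substrate changes by six tenths of a point or more over the second half of the time
- run time (flask): 30 h

**Capture rate.** Binding to free catalyst does not yet make target: catalyst intermediate falls back at 83.1 min⁻¹ and goes forward with partner at 23.5 min⁻¹, so 22.0% of the bindings count. Catalyst intermediate turns over much faster than open intermediate decomposes, so this share holds from moment to moment. A rate of 0.00773 min⁻¹ is then the capture rate: the forward rate constant of binding times [free catalyst] times that share, a pseudo-first-order rate at which open intermediate becomes target, with [free catalyst] and [partner] taken as charged.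

**Two ways.** Capture and decomposition together remove open intermediate at 0.0905 min⁻¹. Attack on substrate adds the side-product constant times [substrate], 0.0367 min⁻¹ at the start, and each such attack consumes a second substrate. Each substrate consumed therefore gives target with the share: capture rate over the sum of 0.0905 min⁻¹ and two times that attack rate. The first way sets [substrate] at half its charge and gives 6.07%. The second way integrates the share from the charge down to zero, which gives the capture rate over two times the starting attack rate, times the logarithm of one plus two times the starting attack rate over 0.0905 min⁻¹: 6.25%. Both rest on the same capture rate, so their nearness is no check on it, and they part in the handling of [substrate]. The share curves upward as [substrate] falls, so the midpoint lies below the mean, and the first way is the one that cheats. Going round once more, 6.25% of target draws 2.12 mM of partner from 68.0 mM, so [partner] as charged stands, and the reckoning stays at 6.25%.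

**The stop.** Substrate opens with a lifetime of 0.922 h, much shorter than the run, so the reckoning expects the substrate to have reacted by the end and target to hold its value afterwards.

**The forecast.** The forecast says all of the substrate has reacted, with conversion 100%, target 6.3%, side product 24% and 6.3% of target long afterwards, on the ground that “Most of the open intermediate decomposes”.

**In the flask.** In the flask, all of the substrate has reacted: conversion 100%, target 6.30% against the reckoned 6.25%, side product 24.1%, and 6.30% of target long afterwards. Decomposition outruns capture by 10.7 to one, and decomposed reagent stands to target at 11.0 to one. In the flask with 0.10 mM of free catalyst, the capture rate becomes 0.0188 min⁻¹, the same integral gives 14.0%, and that flask reads 14.2%.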